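Plan (lignan locants: guaiacyl arm C7–C8–C9, syringyl arm C7'–C8'(OH)–C9'; ring A = O9', C7, C8, C8', C9'; ring B = O9, C7', C8', C8, C9)
Retrosynthesis: after removal of a syringyl O-pivalate, the C8–C8' bond and the O9'–C7 bond are cut together, which opens both rings of the cis-fused 3,7-dioxabicyclo[3.3.0]octane to an acyclic C8' ketone; then the C7=C8 styrene bond (cross-metathesis), the C7'–O9 ether (epoxide opening by allyl alcohol) and the epoxide (from sinapyl alcohol) are cut.
Forward: the sinapyl chain is epoxidised, the C7'–O9–allyl ether is set, C8' is raised to the ketone, the guaiacyl styrene is joined by metathesis, and ring B then ring A form in one operation.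
Enabling feature: the free 4-OH of the guaiacyl ring, para to C7, makes phenol–C7=C8 a vinylogous enol, so C8 is a carbon nucleophile for the C8' carbonyl and C7 becomes the methide carbon of a p-quinone methide; the C9' hydroxyl sits 1,3 to C8' and closes ring A on C7, and both rings share the new C8–C8' bond.
Stereochemistry: C7' comes from a Sharpless epoxidation (L-(+)-tartrate) followed by invertive opening at the benzylic carbon; C8', C8 and C7 are set in the key step under control of C7' and of the cis ring fusion.

Key step: step 7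

Remark: the target SMILES is read as the all-exo (1S,2R,5R,6S) isomer, both aryl groups cis to the bridgehead OH and H; sinapyl alcohol, allyl alcohol and 2-methoxy-4-vinylphenol are taken as commercial.

Step 1
Reactants: 1 sinapyl alcohol
Product: 2 4-[(E)-3-hydroxyprop-1-enyl]-2,6-dimethoxyphenyl pivalate
Conditions: PivCl (1.05 equiv), 1 M NaOH (aq), CH2Cl2, Bu4NHSO4 (cat.), 0 °C
Reagents that add atoms: pivaloyl chloride, CC(C)(C)C(Cl)=O
Why: Schotten–Baumann acylation, in which only the phenol is ionised and the phenoxide should outcompete the neutral allylic alcohol; the ester also lowers the donor strength of the syringyl ring for the later acid steps.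

Step 2
Reactants: 2 4-[(E)-3-hydroxyprop-1-enyl]-2,6-dimethoxyphenyl pivalate
Product: 3 4-[(2S,3S)-3-(hydroxymethyl)oxiran-2-yl]-2,6-dimethoxyphenyl pivalate
Conditions: Ti(OiPr)4 (10 mol %), L-(+)-diisopropyl tartrate (12 mol %), t-BuOOH (2 equiv), 4 Å molecular sieves, CH2Cl2, −20 °C
Reagents that add atoms: tert-butyl hydroperoxide, CC(C)(C)OO
Why: Sharpless asymmetric epoxidation, where the L-(+)-tartrate should give the (2S,3S) epoxy alcohol as it does with (E)-cinnamyl alcohol, and the ester-deactivated arene should keep the benzylic epoxide from opening in the flask.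

Step 3
Reactants: 3 4-[(2S,3S)-3-(hydroxymethyl)oxiran-2-yl]-2,6-dimethoxyphenyl pivalate; 4 allyl alcohol
Product: 5 4-[(1R,2S)-1-(allyloxy)-2,3-dihydroxypropyl]-2,6-dimethoxyphenyl pivalate
Conditions: Ti(OiPr)4 (1.5 equiv), allyl alcohol (solvent), rt to 40 °C; then H2O
Reagents that add atoms: none
Why: Titanium-alkoxide-mediated C3-selective opening of a 2,3-epoxy alcohol, in which the substrate is bound to tetravalent titanium and allyl alcohol attacks the benzylic carbon from the back (SN2, inversion), so that (3S) becomes (R) at C7', the configuration kept to the target.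

Step 4
Reactants: 5 4-[(1R,2S)-1-(allyloxy)-2,3-dihydroxypropyl]-2,6-dimethoxyphenyl pivalate
Product: 6 4-[(1R,2S)-1-(allyloxy)-3-(tert-butyldimethylsilyloxy)-2-hydroxypropyl]-2,6-dimethoxyphenyl pivalate
Conditions: TBSCl (1.05 equiv), imidazole (2 equiv), CH2Cl2, 0 °C
Reagents that add atoms: tert-butyldimethylsilyl chloride, CC(C)(C)[Si](C)(C)Cl
Why: Sterically controlled silylation, which should take the primary hydroxyl of the 1,2-diol and leave the secondary one free for oxidation.

Step 5
Reactants: 6 4-[(1R,2S)-1-(allyloxy)-3-(tert-butyldimethylsilyloxy)-2-hydroxypropyl]-2,6-dimethoxyphenyl pivalate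
Product: 7 4-[(1R)-1-(allyloxy)-3-(tert-butyldimethylsilyloxy)-2-oxopropyl]-2,6-dimethoxyphenyl pivalate
Conditions: Dess–Martin periodinane (1.3 equiv), CH2Cl2, 0 °C to rt
Reagents that add atoms: none
Why: Dess–Martin oxidation of the secondary alcohol to the C8' ketone under non-basic conditions, so that the benzylic α-alkoxy centre C7' should not be enolised.

Step 6
Reactants: 7 4-[(1R)-1-(allyloxy)-3-(tert-butyldimethylsilyloxy)-2-oxopropyl]-2,6-dimethoxyphenyl pivalate; 8 2-methoxy-4-vinylphenol
Product: 9 4-[(1R)-3-(tert-butyldimethylsilyloxy)-1-{[(E)-3-(4-hydroxy-3-methoxyphenyl)prop-2-enyl]oxy}-2-oxopropyl]-2,6-dimethoxyphenyl pivalate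
Conditions: second-generation Hoveyda–Grubbs catalyst RuCl2(H2IMes)(=CH-C6H4-2-OiPr) (5 mol %), 8 (3 equiv), CH2Cl2, 40 °C
Reagents that add atoms: none
Why: Olefin cross-metathesis of an unhindered terminal allyl ether with an excess of a styrene, which should give the E-cinnamyl ether under thermodynamic control with loss of ethylene; the ruthenium carbene tolerates the free phenol.

Step 7
Reactants: 9 4-[(1R)-3-(tert-butyldimethylsilyloxy)-1-{[(E)-3-(4-hydroxy-3-methoxyphenyl)prop-2-enyl]oxy}-2-oxopropyl]-2,6-dimethoxyphenyl pivalate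
Product: 12 4-[(1S,2R,5R,6S)-1-hydroxy-6-(4-hydroxy-3-methoxyphenyl)-3,7-dioxabicyclo[3.3.0]oct-2-yl]-2,6-dimethoxyphenyl pivalate (O-pivaloylfraxiresinol), via free hydroxy ketone 10 (not isolated), via p-quinone methide 11 (not isolated)
Conditions: Sc(OTf)3 (10 mol %), H2O (5 equiv), MeCN (0.01 M), 0 °C to rt
Reagents that add atoms: none
Why: Proposed new method: Sc(OTf)3 and water first cleave the primary silyl ether to hydroxy ketone 10, whose carbonyl, held with the C9' hydroxyl in a five-membered chelate on trivalent scandium, is attacked by C8, the terminus of the vinylogous enol made up of the free para-phenol and the C7=C8 bond, to give the C8' carbinol and p-quinone methide 11, and the C9' hydroxyl then adds to the methide carbon C7 with rearomatisation. The closest known reaction types are the Lewis acid-catalysed intramolecular carbonyl–ene/Prins cyclisation of alkenyl ketones in which a pendant hydroxyl captures the benzylic cation, and the intramolecular alcohol addition to p-quinone methides used in biomimetic furofuran lignan syntheses; a ketone has not been shown as the electrophile for a p-hydroxystyrene in such a cascade. Ring B closes by a 5-exo-trig attack at the carbonyl with C7 left outside the ring (5-(enolexo)-exo-trig), and ring A closes by a 5-exo-trig oxa-1,6-addition to the exocyclic methide. C8' is controlled by the (R)-C7' centre, because the hydroxymethyl arm should take the face of the forming ring anti to the syringyl group and leave the carbonyl oxygen syn to it; C8 is controlled by the ring fusion, because only the isomer with the methide arm cis to the hydroxymethyl arm can close the cis-fused ring A while the other reverts by retro-Prins cleavage; C7 is controlled by C8, the aryl group ending on the convex face trans to the C8–C9 bond as in the closure of pinoresinol-type quinone methides. The step needs carbonyl addition to outrun ionisation of the cinnamyl C9–O9 bond and enolisation toward C7', which the bidentate binding of the hydroxy ketone to scandium, the five-ring tether, high dilution and the electron-poor pivaloyloxy-substituted syringyl ring are meant to secure.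

Step 8
Reactants: 12 O-pivaloylfraxiresinol
Product: 13 fraxiresinol, (1S,2R,5R,6S)-2-(4-hydroxy-3,5-dimethoxyphenyl)-6-(4-hydroxy-3-methoxyphenyl)-3,7-dioxabicyclo[3.3.0]octan-1-ol
Conditions: K2CO3 (0.5 equiv), MeOH, rt to 40 °C; then NH4Cl (aq)
Reagents that add atoms: none
Why: Base-catalysed methanolysis (transesterification) of the aryl pivalate, which should free the syringyl phenol without touching any stereocentre.

Compound list
1 | sinapyl alcohol, (E)-4-(3-hydroxyprop-1-enyl)-2,6-dimethoxyphenol | COc1cc(/C=C/CO)cc(OC)c1O | starting material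
2 | 4-[(E)-3-hydroxyprop-1-enyl]-2,6-dimethoxyphenyl pivalate | COc1cc(/C=C/CO)cc(OC)c1OC(=O)C(C)(C)C | intermediate
3 | 4-[(2S,3S)-3-(hydroxymethyl)oxiran-2-yl]-2,6-dimethoxyphenyl pivalate | OC[C@@H]1O[C@H]1c1cc(OC)c(OC(=O)C(C)(C)C)c(OC)c1 | intermediate
4 | allyl alcohol, prop-2-en-1-ol | C=CCO | starting material
5 | 4-[(1R,2S)-1-(allyloxy)-2,3-dihydroxypropyl]-2,6-dimethoxyphenyl pivalate | OC[C@H](O)[C@H](OCC=C)c1cc(OC)c(OC(=O)C(C)(C)C)c(OC)c1 | intermediate
6 | 4-[(1R,2S)-1-(allyloxy)-3-(tert-butyldimethylsilyloxy)-2-hydroxypropyl]-2,6-dimethoxyphenyl pivalate | CC(C)(C)[Si](C)(C)OC[C@H](O)[C@H](OCC=C)c1cc(OC)c(OC(=O)C(C)(C)C)c(OC)c1 | intermediate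
7 | 4-[(1R)-1-(allyloxy)-3-(tert-butyldimethylsilyloxy)-2-oxopropyl]-2,6-dimethoxyphenyl pivalate | CC(C)(C)[Si](C)(C)OCC(=O)[C@H](OCC=C)c1cc(OC)c(OC(=O)C(C)(C)C)c(OC)c1 | intermediate
8 | 2-methoxy-4-vinylphenol | C=Cc1ccc(O)c(OC)c1 | starting material
9 | 4-[(1R)-3-(tert-butyldimethylsilyloxy)-1-{[(E)-3-(4-hydroxy-3-methoxyphenyl)prop-2-enyl]oxy}-2-oxopropyl]-2,6-dimethoxyphenyl pivalate | CC(C)(C)[Si](C)(C)OCC(=O)[C@H](OC/C=C/c1ccc(O)c(OC)c1)c1cc(OC)c(OC(=O)C(C)(C)C)c(OC)c1 | intermediate
10 | 4-[(1R)-3-hydroxy-1-{[(E)-3-(4-hydroxy-3-methoxyphenyl)prop-2-enyl]oxy}-2-oxopropyl]-2,6-dimethoxyphenyl pivalate (free hydroxy ketone, formed in the flask in step 7) | OCC(=O)[C@H](OC/C=C/c1ccc(O)c(OC)c1)c1cc(OC)c(OC(=O)C(C)(C)C)c(OC)c1 | intermediate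
11 | 4-{(2R,3S,4S)-3-hydroxy-3-(hydroxymethyl)-4-[(3-methoxy-4-oxocyclohexa-2,5-dienylidene)methyl]tetrahydrofuran-2-yl}-2,6-dimethoxyphenyl pivalate (p-quinone methide, formed in the flask in step 7, methide geometry not defined) | OC[C@]1(O)[C@@H](c2cc(OC)c(OC(=O)C(C)(C)C)c(OC)c2)OC[C@@H]1C=C1C=CC(=O)C(OC)=C1 | intermediate
12 | 4-[(1S,2R,5R,6S)-1-hydroxy-6-(4-hydroxy-3-methoxyphenyl)-3,7-dioxabicyclo[3.3.0]oct-2-yl]-2,6-dimethoxyphenyl pivalate (O-pivaloylfraxiresinol) | COc1cc([C@H]2OC[C@]3(O)[C@@H](c4cc(OC)c(OC(=O)C(C)(C)C)c(OC)c4)OC[C@H]23)ccc1O | intermediate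
13 | fraxiresinol, (1S,2R,5R,6S)-2-(4-hydroxy-3,5-dimethoxyphenyl)-6-(4-hydroxy-3-methoxyphenyl)-3,7-dioxabicyclo[3.3.0]octan-1-ol | COc1cc([C@H]2OC[C@]3(O)[C@@H](c4cc(OC)c(O)c(OC)c4)OC[C@H]23)ccc1O | target

Total step count: 8. Longest linear sequence: 8 steps (1 to 13); compounds 4 and 8 enter as commercial partners.

Steps most likely to fail

Step 7 (proposed new method). What may go wrong: heterolysis of the cinnamyl C9–O9 ether or enolisation of the ketone toward C7' may outrun C8–C8' bond formation, or the carbonyl addition may show poor facial selectivity. The fallback uses known chemistry in a stepwise, reductive-then-oxidative order and sets out from 9. SmI2/HMPA/t-BuOH in THF at −78 °C should effect a ketyl–olefin 5-exo cyclisation onto the styrene, with the samarium alkoxide and the styrene arm on opposite faces, and give after protonation the olivil-type 4-[(2R,3S,4S)-3-(tert-butyldimethylsilyloxymethyl)-3-hydroxy-4-(4-hydroxy-3-methoxybenzyl)tetrahydrofuran-2-yl]-2,6-dimethoxyphenyl pivalate F1, in which the C8–C8' bond is in place. TBAF/AcOH in THF should then free the primary alcohol to the triol 4-[(2R,3S,4S)-3-hydroxy-3-(hydroxymethyl)-4-(4-hydroxy-3-methoxybenzyl)tetrahydrofuran-2-yl]-2,6-dimethoxyphenyl pivalate F2. DDQ in CH2Cl2 at 0 °C should dehydrogenate the p-hydroxybenzyl group to the quinone methide 11, which the C9' hydroxyl closes to 12, where the route is rejoined.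

Step 6. What may go wrong: migration of the allyl ether double bond by ruthenium hydrides, self-metathesis of the vinylphenol and catalyst decay by the phenol may leave conversion low or erode the E geometry. The fallback sets out from 7 and replaces metathesis by a base-free oxidative boron Heck arylation of the terminal alkene with 4-hydroxy-3-methoxyphenylboronic acid pinacol ester [Pd(OAc)2 with 1,2-bis(phenylsulfinyl)ethane (10 mol %), benzoquinone, AcOH, dioxane, rt]. Chelation of divalent palladium by the ether oxygen should direct β-hydride elimination to the E-styrene, so the fallback comes back to the route at 9 without a new intermediate.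

Step 3. What may go wrong: sluggish alcoholysis may force heating, with transfer of the pivaloyl group to titanium alkoxide, isopropoxide competing as nucleophile, or partial SN1 opening that erodes the C7' configuration. The fallback sets out from 3 and reverses the order of protection and opening. Silylation (TBSCl, imidazole, CH2Cl2) should give the epoxy silyl ether 4-[(2S,3S)-3-(tert-butyldimethylsilyloxymethyl)oxiran-2-yl]-2,6-dimethoxyphenyl pivalate F3. This is then opened with allyl alcohol under catalytic BF3·OEt2 in CH2Cl2 at −30 °C, where regiochemistry comes from benzylic activation of the acid-bound epoxide and not from a titanium chelate, and no metal alkoxide is present. Inversion at the benzylic carbon should give 6, where the route is rejoined.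

Further compounds
F1 | step 7 | 4-[(2R,3S,4S)-3-(tert-butyldimethylsilyloxymethyl)-3-hydroxy-4-(4-hydroxy-3-methoxybenzyl)tetrahydrofuran-2-yl]-2,6-dimethoxyphenyl pivalate | CC(C)(C)[Si](C)(C)OC[C@]1(O)[C@@H](c2cc(OC)c(OC(=O)C(C)(C)C)c(OC)c2)OC[C@@H]1Cc1ccc(O)c(OC)c1
F2 | step 7 | 4-[(2R,3S,4S)-3-hydroxy-3-(hydroxymethyl)-4-(4-hydroxy-3-methoxybenzyl)tetrahydrofuran-2-yl]-2,6-dimethoxyphenyl pivalate | OC[C@]1(O)[C@@H](c2cc(OC)c(OC(=O)C(C)(C)C)c(OC)c2)OC[C@@H]1Cc1ccc(O)c(OC)c1
F0 | step 6 | none | none
F3 | step 3 | 4-[(2S,3S)-3-(tert-butyldimethylsilyloxymethyl)oxiran-2-yl]-2,6-dimethoxyphenyl pivalate | CC(C)(C)[Si](C)(C)OC[C@@H]1O[C@H]1c1cc(OC)c(OC(=O)C(C)(C)C)c(OC)c1
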